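**Retrosynthetic overview**
1. The target comes from its aryl mesylate, which comes from a 4-amino-5-bromo precursor by hydrodediazoniation. That precursor goes back (NH2-directed bromination, nitro reduction, O-mesylation) to 2-(3,5-dibromo-2-methoxyphenoxy)-4-nitrophenol. The nitrogen is a traceless director that places Br para to the ether oxygen.
2. Key disconnection: the nitrophenol ring is cut into a C3 ketone unit, 1-(3,5-dibromo-2-methoxyphenoxy)propan-2-one, and a C3 dialdehyde unit, sodium nitromalonaldehyde. An intermolecular aldol condensation joins them and a second aldol condensation closes the ring.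
3. The aryloxyacetone comes from 3,5-dibromo-2-methoxyphenol and chloroacetone (Williamson), so the bridging oxygen is in place before the second ring exists.
4. 3,5-Dibromo-2-methoxyphenol comes from 3,5-dibromosalicylaldehyde by O-methylation, then Baeyer–Villiger oxidation and saponification.
5. Ring order: the dibromoanisole ring is bought intact. The bromophenol ring is the only ring formed (step 4), and it forms directly at the aromatic oxidation level.

Assumption: the target has no stereocentre and its diaryl ether axes rotate freely, so it is achiral and needs no stereocontrol; sodium nitromalonaldehyde monohydrate is taken as a catalogue reagent.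

**Step 1**
Reactants: 1 3,5-dibromo-2-hydroxybenzaldehyde
Product: 2 3,5-dibromo-2-methoxybenzaldehyde
Conditions: MeI, K2CO3, DMF, rt
Reagents that add atoms: iodomethane, CI
Why: Williamson-type O-methylation (SN2 on MeI) of the acidic phenol, which is the only nucleophilic site once carbonate has deprotonated it.

**Step 2**
Reactants: 2 3,5-dibromo-2-methoxybenzaldehyde
Product: 4 3,5-dibromo-2-methoxyphenol, via 3,5-dibromo-2-methoxyphenyl formate 3 (not isolated)
Conditions: mCPBA, CH2Cl2, reflux; then NaOH, MeOH/H2O, rt; HCl
Reagents that add atoms: mCPBA (3-chloroperoxybenzoic acid), O=C(OO)c1cccc(Cl)c1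
Why: Baeyer–Villiger oxidation in which the ortho-alkoxy aryl group migrates from the Criegee adduct in preference to hydride, and mild saponification of the formate then frees the phenol while the aryl bromides and the methyl ether are inert to peracid and cold hydroxide.

**Step 3**
Reactants: 4 3,5-dibromo-2-methoxyphenol; 5 chloroacetone
Product: 6 1-(3,5-dibromo-2-methoxyphenoxy)propan-2-one
Conditions: K2CO3, acetone, reflux
Reagents that add atoms: none
Why: Williamson ether synthesis, an SN2 displacement by the phenoxide on the very reactive α-chloroketone under a base too weak to cause much ketone self-condensation.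

**Step 4 (key step)**
Reactants: 6 1-(3,5-dibromo-2-methoxyphenoxy)propan-2-one; 7 sodium nitromalonaldehyde monohydrate
Product: 9 2-(3,5-dibromo-2-methoxyphenoxy)-4-nitrophenol, via open-chain aldol condensation product 8 (not isolated)
Conditions: NaOH, EtOH/H2O, 0 °C → rt, 2–3 d; then HCl
Reagents that add atoms: none
Why: An intermolecular aldol condensation of the enolate of 6 (at the more acidic ArO–CH2 carbon) with one formyl group of 7 joins the two fragments, and an intramolecular aldol condensation of the CH3 group on the second formyl group followed by tautomerisation gives the benzene ring directly (the classical nitromalonaldehyde [3+3] phenol synthesis, as in acetone → 4-nitrophenol or dibenzyl ketone → 4-nitro-2,6-diphenylphenol), with only one regioisomer possible because both α-carbons of the ketone end up in the ring.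

**Step 5**
Reactants: 9 2-(3,5-dibromo-2-methoxyphenoxy)-4-nitrophenol
Product: 10 2-(3,5-dibromo-2-methoxyphenoxy)-4-nitrophenyl methanesulfonate
Conditions: MsCl, Et3N, CH2Cl2, 0 °C
Reagents that add atoms: methanesulfonyl chloride, CS(=O)(=O)Cl
Why: O-sulfonylation of the acidic nitrophenol gives an acid-stable, electron-withdrawing mask that prevents quinone-imine formation after nitro reduction and stops this oxygen from competing as a director in the bromination.

**Step 6**
Reactants: 10 2-(3,5-dibromo-2-methoxyphenoxy)-4-nitrophenyl methanesulfonate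
Product: 11 4-amino-2-(3,5-dibromo-2-methoxyphenoxy)phenyl methanesulfonate
Conditions: Fe powder, AcOH/EtOH/H2O, 70 °C
Reagents that add atoms: none
Why: Béchamp-type iron reduction takes the nitro group to the aniline by electron transfer without touching the C–Br bonds (which hydrogenation over Pd would endanger) or the sulfonate ester.

**Step 7**
Reactants: 11 4-amino-2-(3,5-dibromo-2-methoxyphenoxy)phenyl methanesulfonate
Product: 12 4-amino-5-bromo-2-(3,5-dibromo-2-methoxyphenoxy)phenyl methanesulfonate
Conditions: NBS (1.0 equiv), MeCN, −10 → 0 °C, dark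
Reagents that add atoms: N-bromosuccinimide, O=C1CCC(=O)N1Br
Why: Electrophilic aromatic bromination controlled by the amino group, whose para position is blocked and whose C3 ortho position is squeezed between NH2 and OAr, so C5 (ortho to NH2 and para to the ether oxygen) reacts while the dibromoanisole ring is far less electron-rich.

**Step 8**
Reactants: 12 4-amino-5-bromo-2-(3,5-dibromo-2-methoxyphenoxy)phenyl methanesulfonate
Product: 14 5-bromo-2-(3,5-dibromo-2-methoxyphenoxy)phenyl methanesulfonate, via arenediazonium hydrogen sulfate 13 (not isolated)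
Conditions: NaNO2, H2SO4, AcOH/H2O, 0 °C; then 50% aq H3PO2, 0 °C → rt
Reagents that add atoms: none
Why: Diazotisation followed by hypophosphorous acid hydrodediazoniation (radical-chain reduction of ArN2+) replaces the spent directing group by hydrogen, and because the diazonium group is meta to the aryloxy group no Pschorr-type cyclisation can compete.

**Step 9**
Reactants: 14 5-bromo-2-(3,5-dibromo-2-methoxyphenoxy)phenyl methanesulfonate
Product: 15 5-bromo-2-(3,5-dibromo-2-methoxyphenoxy)phenol (target)
Conditions: NaOH, MeOH/THF/H2O, 60 °C; then HCl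
Reagents that add atoms: none
Why: Alkaline cleavage of the aryl sulfonate ester (hydroxide attacks the sulfonyl group and phenoxide leaves) frees the phenol, and the unactivated aryl bromides, the aryl methyl ether and the diaryl ether do not react with aqueous hydroxide at 60 °C.

**Compound list**
1 | 3,5-dibromo-2-hydroxybenzaldehyde (3,5-dibromosalicylaldehyde) | O=Cc1cc(Br)cc(Br)c1O | starting material
2 | 3,5-dibromo-2-methoxybenzaldehyde | COc1c(Br)cc(Br)cc1C=O | intermediate
3 | 3,5-dibromo-2-methoxyphenyl formate | COc1c(Br)cc(Br)cc1OC=O | intermediate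
4 | 3,5-dibromo-2-methoxyphenol | COc1c(Br)cc(Br)cc1O | intermediate
5 | chloroacetone (1-chloropropan-2-one) | CC(=O)CCl | starting material
6 | 1-(3,5-dibromo-2-methoxyphenoxy)propan-2-one | COc1c(Br)cc(Br)cc1OCC(C)=O | intermediate
7 | sodium nitromalonaldehyde monohydrate | [Na+].[O-]C=C(C=O)[N+](=O)[O-].O | starting material
8 | 3-(3,5-dibromo-2-methoxyphenoxy)-6-hydroxy-5-nitrohexa-3,5-dien-2-one (enol form of the aldehyde, present as its sodium salt) | COc1c(Br)cc(Br)cc1OC(=CC(=CO)[N+](=O)[O-])C(C)=O | intermediate
9 | 2-(3,5-dibromo-2-methoxyphenoxy)-4-nitrophenol | COc1c(Br)cc(Br)cc1Oc1cc([N+](=O)[O-])ccc1O | intermediate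
10 | 2-(3,5-dibromo-2-methoxyphenoxy)-4-nitrophenyl methanesulfonate | COc1c(Br)cc(Br)cc1Oc1cc([N+](=O)[O-])ccc1OS(C)(=O)=O | intermediate
11 | 4-amino-2-(3,5-dibromo-2-methoxyphenoxy)phenyl methanesulfonate | COc1c(Br)cc(Br)cc1Oc1cc(N)ccc1OS(C)(=O)=O | intermediate
12 | 4-amino-5-bromo-2-(3,5-dibromo-2-methoxyphenoxy)phenyl methanesulfonate | COc1c(Br)cc(Br)cc1Oc1cc(N)c(Br)cc1OS(C)(=O)=O | intermediate
13 | 2-bromo-5-(3,5-dibromo-2-methoxyphenoxy)-4-(methylsulfonyloxy)benzenediazonium hydrogen sulfate | COc1c(Br)cc(Br)cc1Oc1cc([N+]#N)c(Br)cc1OS(C)(=O)=O.OS(=O)(=O)[O-] | intermediate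
14 | 5-bromo-2-(3,5-dibromo-2-methoxyphenoxy)phenyl methanesulfonate | COc1c(Br)cc(Br)cc1Oc1ccc(Br)cc1OS(C)(=O)=O | intermediate
15 | 5-bromo-2-(3,5-dibromo-2-methoxyphenoxy)phenol (achiral) | COc1c(Br)cc(Br)cc1Oc1ccc(Br)cc1O | target

**Total step count:** 9
**Longest linear sequence:** 9 steps (1 → 15)

**Three steps most likely to fail**

Step 4. In alkali, 6 can self-condense and 7 can decompose faster than the ring forms. Salt 7 is also shock- and heat-sensitive and limits forcing conditions.
The fallback sets out from 4 and comes back to the route at 15. The potassium salt of 4 displaces fluoride from purchased 5-bromo-2-fluorobenzaldehyde (O=Cc1cc(Br)ccc1F) by SNAr (K2CO3, DMAc, 100 °C). This gives 5-bromo-2-(3,5-dibromo-2-methoxyphenoxy)benzaldehyde F4. Baeyer–Villiger oxidation with mCPBA in CH2Cl2 gives 5-bromo-2-(3,5-dibromo-2-methoxyphenoxy)phenyl formate F5. Saponification with NaOH/MeOH then gives 15 directly, with the bromine already para to the ether oxygen.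

Step 2. The two bromines meta to the migrating carbon lower its migratory aptitude, so hydride migration to the benzoic acid may compete.
The fallback sets out from 2 and comes back at 4. MeMgBr (THF, 0 °C) adds to the aldehyde to give racemic 1-(3,5-dibromo-2-methoxyphenyl)ethanol F1. Dess–Martin periodinane oxidises it to 1-(3,5-dibromo-2-methoxyphenyl)ethanone F2. Baeyer–Villiger oxidation of this methyl ketone (mCPBA, TFA, CH2Cl2) has no hydride to migrate, and aryl clearly beats methyl, so it gives 3,5-dibromo-2-methoxyphenyl acetate F3. Saponification with NaOH/MeOH gives 4.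

Step 7. The free aniline may brominate a second time at C3 or be oxidised by NBS.
The fallback sets out from 11 and comes back at 12. Ac2O/pyridine gives 4-acetamido-2-(3,5-dibromo-2-methoxyphenoxy)phenyl methanesulfonate F6, whose tempered ring takes up only one bromine. Br2 with NaOAc in AcOH at rt gives 4-acetamido-5-bromo-2-(3,5-dibromo-2-methoxyphenoxy)phenyl methanesulfonate F7. Acid hydrolysis of the amide (6 M HCl, EtOH, reflux), to which the mesylate is stable, gives 12.

**Further compounds**
F1 | step 2 | 1-(3,5-dibromo-2-methoxyphenyl)ethanol (racemic) | COc1c(Br)cc(Br)cc1C(C)O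
F2 | step 2 | 1-(3,5-dibromo-2-methoxyphenyl)ethanone | COc1c(Br)cc(Br)cc1C(C)=O
F3 | step 2 | 3,5-dibromo-2-methoxyphenyl acetate | COc1c(Br)cc(Br)cc1OC(C)=O
F4 | step 4 | 5-bromo-2-(3,5-dibromo-2-methoxyphenoxy)benzaldehyde | COc1c(Br)cc(Br)cc1Oc1ccc(Br)cc1C=O
F5 | step 4 | 5-bromo-2-(3,5-dibromo-2-methoxyphenoxy)phenyl formate | COc1c(Br)cc(Br)cc1Oc1ccc(Br)cc1OC=O
F6 | step 7 | 4-acetamido-2-(3,5-dibromo-2-methoxyphenoxy)phenyl methanesulfonate | COc1c(Br)cc(Br)cc1Oc1cc(NC(C)=O)ccc1OS(C)(=O)=O
F7 | step 7 | 4-acetamido-5-bromo-2-(3,5-dibromo-2-methoxyphenoxy)phenyl methanesulfonate | COc1c(Br)cc(Br)cc1Oc1cc(NC(C)=O)c(Br)cc1OS(C)(=O)=O
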